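**Retrosynthetic overview**
1. Target 20 is cut at C2–C1' (quaternary chroman carbon to first side-chain carbon). C1' becomes the terminus of the C16 alkyne 13, and C2 becomes the electrophilic carbon of a 4-siloxybenzopyrylium made from the flat, achiral chromone 5.
2. Enabling feature: C2 is bound to the ring oxygen O1 of the dihydropyran ring B and lies beta to the benzylic C4 next to arene ring A. The unit O1–C2=C3–C4=O can therefore be drawn as a chromone, and O-silylation at the C4 oxygen aromatises ring B and makes C2 the site of nucleophilic attack.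
3. Ring order: ring A is bought (4-methoxy-2-methylphenol). Ring B is closed early at the pyranone level (Fries rearrangement, Claisen condensation, cyclodehydration). The key step closes no ring, and ring B is brought down to the chroman level last.
4. Alkyne 13 comes from (R)-citronellyl bromide (C8' and the C11'=C12' alkene) and (S)-3-bromo-2-methylpropan-1-ol (C4'), joined by copper-catalysed Grignard coupling, followed by acetylide displacement of a tosylate.
5. Endgame: the extra oxidation level (C1'≡C2' and C4=O) is removed by chemoselective hydrogenation, then NaBH4 and Et3SiH/BF3·OEt2, followed by O-demethylation.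

Key step: step 8

Assumption: locants O1, C2–C4, C4a, C5–C8, C8a are used for the chroman and C1'–C13' for the side chain; by the sequence rules the target is (2R,4'R,8'S), C8' having the spatial arrangement of the natural phytyl-type chain although its descriptor is S because of the C11'=C12' double bond.

**Route**

Step 1
Reactants: 1 4-methoxy-2-methylphenol
Product: 3 1-(2-hydroxy-5-methoxy-3-methylphenyl)ethan-1-one, via 4-methoxy-2-methylphenyl acetate 2 (not isolated)
Conditions: Ac2O, BF3·OEt2, 90 °C; aq. NaOAc work-up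
Reagents that add atoms: acetic anhydride, CC(=O)OC(C)=O
Why: O-acetylation followed by BF3-promoted Fries rearrangement should place the acetyl group on the only free position ortho to the phenol oxygen (the other ortho position carries CH3, the para position OCH3), the product being held as a boron chelate until work-up.

Step 2
Reactants: 3 1-(2-hydroxy-5-methoxy-3-methylphenyl)ethan-1-one
Product: 5 6-methoxy-2,8-dimethyl-4H-chromen-4-one, via beta-diketone 4 (not isolated)
Conditions: NaH, EtOAc, THF, reflux; then conc. HCl (cat.), AcOH, 100 °C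
Reagents that add atoms: ethyl acetate, CCOC(C)=O
Why: Claisen condensation of the methyl ketone enolate with ethyl acetate gives the 1,3-diketone, and acid-catalysed cyclodehydration of the phenol onto the distal carbonyl should close ring B as the 2-methylchromone.

Step 3
Reactants: 6 (S)-3-bromo-2-methylpropan-1-ol
Product: 7 (S)-(3-bromo-2-methylpropoxy)(tert-butyl)dimethylsilane
Conditions: TBSCl, imidazole, CH2Cl2, 0 °C → rt
Reagents that add atoms: tert-butyldimethylsilyl chloride, CC(C)(C)[Si](C)(C)Cl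
Why: Standard silylation of a primary alcohol masks the hydroxyl for the Grignard coupling and does not touch the stereocentre.

Step 4
Reactants: 8 (R)-citronellyl bromide [(6R)-8-bromo-2,6-dimethyloct-2-ene]; 7 (S)-(3-bromo-2-methylpropoxy)(tert-butyl)dimethylsilane
Product: 10 tert-butyldimethyl{[(2R,6S)-2,6,10-trimethylundec-9-en-1-yl]oxy}silane, via citronellylmagnesium bromide 9 (not isolated)
Conditions: Mg, THF, 40 °C; then 7, Li2CuCl4 (3 mol %), NMP, THF, −20 °C → rt
Reagents that add atoms: none
Why: Copper-catalysed sp3–sp3 cross-coupling of a primary alkyl Grignard reagent with a primary alkyl bromide should join the two chiral-pool pieces, and since neither reacting carbon is stereogenic both methyl-bearing centres are carried over unchanged.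

Step 5
Reactants: 10 tert-butyldimethyl{[(2R,6S)-2,6,10-trimethylundec-9-en-1-yl]oxy}silane
Product: 11 (2R,6S)-2,6,10-trimethylundec-9-en-1-ol
Conditions: Bu4NF, THF, rt
Reagents that add atoms: none
Why: Fluoride-induced desilylation of a primary silyl ether is reliable and leaves the trisubstituted alkene alone.

Step 6
Reactants: 11 (2R,6S)-2,6,10-trimethylundec-9-en-1-ol
Product: 12 (2R,6S)-2,6,10-trimethylundec-9-en-1-yl 4-methylbenzenesulfonate
Conditions: TsCl, Et3N, DMAP (cat.), CH2Cl2, 0 °C → rt
Reagents that add atoms: p-toluenesulfonyl chloride, Cc1ccc(cc1)S(=O)(=O)Cl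
Why: Sulfonylation of the primary alcohol gives a leaving group for the SN2 chain extension without affecting the adjacent stereocentre.

Step 7
Reactants: 12 (2R,6S)-2,6,10-trimethylundec-9-en-1-yl 4-methylbenzenesulfonate
Product: 13 (4R,8S)-4,8,12-trimethyltridec-11-en-1-yne
Conditions: LiC≡CH·H2NCH2CH2NH2, DMSO, rt
Reagents that add atoms: lithium acetylide (used as its ethylenediamine complex), [Li]C#C
Why: SN2 alkylation of lithium acetylide by a beta-branched primary tosylate in DMSO should give the terminal alkyne, the displacement taking place at a CH2 group so that C4 keeps its configuration.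

Step 8
Reactants: 5 6-methoxy-2,8-dimethyl-4H-chromen-4-one; 13 (4R,8S)-4,8,12-trimethyltridec-11-en-1-yne
Product: 16 (2S)-6-methoxy-2,8-dimethyl-2-[(4R,8S)-4,8,12-trimethyltridec-11-en-1-yn-1-yl]-2,3-dihydro-4H-chromen-4-one, via siloxybenzopyrylium triflate 14 (not isolated), via enol silyl ether 15 (not isolated)
Conditions: 5 (1.5 equiv), TBSOTf, 1,2-dichloroethane, 60 °C; then 13, CuI (10 mol %), indane-fused bis(oxazoline) ligand (12 mol %), iPr2NEt, toluene, −78 → −40 °C; then 1 M HCl, THF, 0 °C
Reagents that add atoms: none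
Why: Proposed new method: O-silylation of the C4 carbonyl oxygen of 5 aromatises ring B to the 4-siloxybenzopyrylium 14, and a monovalent copper acetylide formed from 13, CuI and iPr2NEt within the chiral bis(oxazoline) ligand should add irreversibly to C2, the carbon flanked by O1 and the 2-methyl group, to give enol silyl ether 15, which dilute acid unmasks as ketone 16. The closest known reaction type is the CuI/bis(oxazoline)-catalysed enantioselective alkynylation of 4-siloxybenzopyrylium triflates generated from chromones that carry hydrogen or an ester group at C2; a 2-alkyl benzopyrylium has not been shown as the acceptor. No ring is closed, since ring B is already in place and only passes from the planar pyrylium level to the 2H-pyran level. The one new stereocentre, C2, is set by the catalyst through attack on the Re face of C2 (the face on which O1, C3 and CH3 run clockwise), which gives (2S)-16, the spatial arrangement of 2R in the target; the ligand antipode that does this is to be fixed in a model run with a simple alkyne, and the remote C4' and C8' centres of 13 should have no influence. The step needs attack at C2 instead of C4, which the bulky siloxy group on C4 and the higher cationic character of the O1-bound C2 should secure. It also needs C–C bond formation to outrun deprotonation of the 2-methyl group, which should be reversible in the presence of iPr2NEt·HOTf while acetylide transfer is not.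

Step 9
Reactants: 16 (2S)-6-methoxy-2,8-dimethyl-2-[(4R,8S)-4,8,12-trimethyltridec-11-en-1-yn-1-yl]-2,3-dihydro-4H-chromen-4-one
Product: 17 (2R)-6-methoxy-2,8-dimethyl-2-[(4R,8S)-4,8,12-trimethyltridec-11-en-1-yl]-2,3-dihydro-4H-chromen-4-one
Conditions: H2 (1 atm), RhCl(PPh3)3 (5 mol %), benzene–EtOH 1:1, rt, stopped after 2 equiv H2
Reagents that add atoms: none
Why: Homogeneous hydrogenation with RhCl(PPh3)3 reduces alkynes and 1,2-disubstituted alkenes far faster than trisubstituted alkenes, so the C1'≡C2' bond should be saturated through the cis-alkene while the C11'=C12' alkene and the aryl ketone survive, C2 being untouched (its descriptor changes to R only through the priority change).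

Step 10
Reactants: 17 (2R)-6-methoxy-2,8-dimethyl-2-[(4R,8S)-4,8,12-trimethyltridec-11-en-1-yl]-2,3-dihydro-4H-chromen-4-one
Product: 18 (2R,4RS)-6-methoxy-2,8-dimethyl-2-[(4R,8S)-4,8,12-trimethyltridec-11-en-1-yl]-3,4-dihydro-2H-chromen-4-ol (mixture of C4 epimers)
Conditions: NaBH4, MeOH–THF, 0 °C
Reagents that add atoms: none
Why: Borohydride reduction of the aryl ketone is faster than any base-induced retro-oxa-Michael opening of ring B, and the C4 configuration is irrelevant because C4 becomes CH2 in the next step.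

Step 11
Reactants: 18 (2R,4RS)-6-methoxy-2,8-dimethyl-2-[(4R,8S)-4,8,12-trimethyltridec-11-en-1-yl]-3,4-dihydro-2H-chromen-4-ol
Product: 19 (2R)-6-methoxy-2,8-dimethyl-2-[(4R,8S)-4,8,12-trimethyltridec-11-en-1-yl]-3,4-dihydro-2H-chromene
Conditions: Et3SiH, BF3·OEt2, CH2Cl2, −78 → −20 °C
Reagents that add atoms: none
Why: Ionic hydrogenation: the Lewis acid ionises the benzylic C4–OH to a cation stabilised through ring A by the ortho ring oxygen O1, and Et3SiH traps it at low temperature under conditions free of protic acid that should spare the trisubstituted alkene.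

Step 12
Reactants: 19 (2R)-6-methoxy-2,8-dimethyl-2-[(4R,8S)-4,8,12-trimethyltridec-11-en-1-yl]-3,4-dihydro-2H-chromene
Product: 20 (2R)-2,8-dimethyl-2-[(4R,8S)-4,8,12-trimethyltridec-11-en-1-yl]-3,4-dihydro-2H-chromen-6-ol (target)
Conditions: NaSEt, DMF, 120 °C, argon; then dilute HCl work-up
Reagents that add atoms: none
Why: Ethanethiolate cleaves the aryl methyl ether by SN2 attack at the methyl carbon, whereas the O1–C2 ether has a tertiary alkyl carbon that cannot react this way, and the alkene and all three stereocentres are inert to the conditions.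

**Compound list**
1 | 4-methoxy-2-methylphenol | Cc1cc(OC)ccc1O | starting material
2 | 4-methoxy-2-methylphenyl acetate | CC(=O)Oc1ccc(OC)cc1C | intermediate (not isolated)
3 | 1-(2-hydroxy-5-methoxy-3-methylphenyl)ethan-1-one | CC(=O)c1cc(OC)cc(C)c1O | intermediate
4 | 1-(2-hydroxy-5-methoxy-3-methylphenyl)butane-1,3-dione | CC(=O)CC(=O)c1cc(OC)cc(C)c1O | intermediate (not isolated)
5 | 6-methoxy-2,8-dimethyl-4H-chromen-4-one | CC1=CC(=O)c2cc(OC)cc(C)c2O1 | intermediate
6 | (S)-3-bromo-2-methylpropan-1-ol | BrC[C@@H](C)CO | starting material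
7 | (S)-(3-bromo-2-methylpropoxy)(tert-butyl)dimethylsilane | BrC[C@@H](C)CO[Si](C)(C)C(C)(C)C | intermediate
8 | (R)-citronellyl bromide, (6R)-8-bromo-2,6-dimethyloct-2-ene | CC(C)=CCC[C@@H](C)CCBr | starting material
9 | (R)-citronellylmagnesium bromide | CC(C)=CCC[C@@H](C)CC[Mg]Br | intermediate (not isolated)
10 | tert-butyldimethyl{[(2R,6S)-2,6,10-trimethylundec-9-en-1-yl]oxy}silane | CC(C)=CCC[C@@H](C)CCC[C@@H](C)CO[Si](C)(C)C(C)(C)C | intermediate
11 | (2R,6S)-2,6,10-trimethylundec-9-en-1-ol | CC(C)=CCC[C@@H](C)CCC[C@@H](C)CO | intermediate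
12 | (2R,6S)-2,6,10-trimethylundec-9-en-1-yl 4-methylbenzenesulfonate | CC(C)=CCC[C@@H](C)CCC[C@@H](C)COS(=O)(=O)c1ccc(C)cc1 | intermediate
13 | (4R,8S)-4,8,12-trimethyltridec-11-en-1-yne | CC(C)=CCC[C@@H](C)CCC[C@@H](C)CC#C | intermediate
14 | 4-[(tert-butyldimethylsilyl)oxy]-6-methoxy-2,8-dimethylchromenylium trifluoromethanesulfonate | Cc1cc(O[Si](C)(C)C(C)(C)C)c2cc(OC)cc(C)c2[o+]1.[O-]S(=O)(=O)C(F)(F)F | intermediate (not isolated)
15 | tert-butyl({(2S)-6-methoxy-2,8-dimethyl-2-[(4R,8S)-4,8,12-trimethyltridec-11-en-1-yn-1-yl]-2H-chromen-4-yl}oxy)dimethylsilane | CC(C)=CCC[C@@H](C)CCC[C@@H](C)CC#C[C@]1(C)C=C(O[Si](C)(C)C(C)(C)C)c2cc(OC)cc(C)c2O1 | intermediate (not isolated)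
16 | (2S)-6-methoxy-2,8-dimethyl-2-[(4R,8S)-4,8,12-trimethyltridec-11-en-1-yn-1-yl]-2,3-dihydro-4H-chromen-4-one | CC(C)=CCC[C@@H](C)CCC[C@@H](C)CC#C[C@]1(C)CC(=O)c2cc(OC)cc(C)c2O1 | intermediate
17 | (2R)-6-methoxy-2,8-dimethyl-2-[(4R,8S)-4,8,12-trimethyltridec-11-en-1-yl]-2,3-dihydro-4H-chromen-4-one | CC(C)=CCC[C@@H](C)CCC[C@@H](C)CCC[C@]1(C)CC(=O)c2cc(OC)cc(C)c2O1 | intermediate
18 | (2R,4RS)-6-methoxy-2,8-dimethyl-2-[(4R,8S)-4,8,12-trimethyltridec-11-en-1-yl]-3,4-dihydro-2H-chromen-4-ol | CC(C)=CCC[C@@H](C)CCC[C@@H](C)CCC[C@]1(C)CC(O)c2cc(OC)cc(C)c2O1 | intermediate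
19 | (2R)-6-methoxy-2,8-dimethyl-2-[(4R,8S)-4,8,12-trimethyltridec-11-en-1-yl]-3,4-dihydro-2H-chromene | CC(C)=CCC[C@@H](C)CCC[C@@H](C)CCC[C@]1(C)CCc2cc(OC)cc(C)c2O1 | intermediate
20 | (2R)-2,8-dimethyl-2-[(4R,8S)-4,8,12-trimethyltridec-11-en-1-yl]-3,4-dihydro-2H-chromen-6-ol | CC(C)=CCC[C@@H](C)CCC[C@@H](C)CCC[C@]1(C)CCc2cc(O)cc(C)c2O1 | target

**Step count**
Total: 12 steps. Longest linear sequence: 10 steps (steps 3–12).

**Steps most likely to fail, with fallbacks**

Step 8 (bears the label). Deprotonation of the 2-methyl group of 14 (anhydrobase formation and oligomerisation) may outrun acetylide transfer, or the facial selectivity may be poor with an aliphatic alkyne. The fallback uses known chemistry, sets out from 3 (with 13) and comes back to the route at 19. The C2 methyl group is replaced by an ester, the acceptor class for which this copper-catalysed alkynylation to tertiary ethers is established, and the ester is reduced to the methyl group afterwards.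
- Claisen condensation of 3 with diethyl oxalate (NaOEt, EtOH) should give ethyl 4-(2-hydroxy-5-methoxy-3-methylphenyl)-2,4-dioxobutanoate F1.
- F1 is cyclised without isolation (HCl, AcOH) to ethyl 6-methoxy-8-methyl-4-oxo-4H-chromene-2-carboxylate F2.
- TBSOTf converts F2 into 4-[(tert-butyldimethylsilyl)oxy]-2-(ethoxycarbonyl)-6-methoxy-8-methylchromenylium trifluoromethanesulfonate F3.
- F3 with 13, CuI, the bis(oxazoline) ligand and iPr2NEt should give ethyl (2S)-4-[(tert-butyldimethylsilyl)oxy]-6-methoxy-8-methyl-2-[(4R,8S)-4,8,12-trimethyltridec-11-en-1-yn-1-yl]-2H-chromene-2-carboxylate F4.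
- Dilute HCl then gives ethyl (2S)-6-methoxy-8-methyl-4-oxo-2-[(4R,8S)-4,8,12-trimethyltridec-11-en-1-yn-1-yl]chromane-2-carboxylate F5.
- Hydrogenation as in step 9 gives ethyl (2R)-6-methoxy-8-methyl-4-oxo-2-[(4R,8S)-4,8,12-trimethyltridec-11-en-1-yl]chromane-2-carboxylate F6.
- LiAlH4 (THF, 0 °C) reduces ester and ketone to (2R,4RS)-2-(hydroxymethyl)-6-methoxy-8-methyl-2-[(4R,8S)-4,8,12-trimethyltridec-11-en-1-yl]chroman-4-ol F7.
- Et3SiH/BF3·OEt2 removes the benzylic hydroxyl to give {(2R)-6-methoxy-8-methyl-2-[(4R,8S)-4,8,12-trimethyltridec-11-en-1-yl]chroman-2-yl}methanol F8.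
- TsCl/pyridine gives {(2R)-6-methoxy-8-methyl-2-[(4R,8S)-4,8,12-trimethyltridec-11-en-1-yl]chroman-2-yl}methyl 4-methylbenzenesulfonate F9.
- LiEt3BH (THF, reflux) reduces the tosylate to the C2 methyl group of 19.

Step 9. Over-reduction of the C11'=C12' alkene, or stalling at the hindered cis-alkene next to the quaternary C2, may spoil the chemoselective hydrogenation. The fallback sets out from 16 and comes back at 17, and masks the alkene as an epoxide so that an unselective catalyst can be used.
- mCPBA (NaHCO3, CH2Cl2, 0 °C) should epoxidise only the electron-rich trisubstituted alkene to (2S)-2-[(4R,8S)-10-(3,3-dimethyloxiran-2-yl)-4,8-dimethyldec-1-yn-1-yl]-6-methoxy-2,8-dimethylchroman-4-one F10 (both oxirane epimers).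
- H2, Pd/C, EtOAc saturates the triple bond to (2R)-2-[(4R,8S)-10-(3,3-dimethyloxiran-2-yl)-4,8-dimethyldecyl]-6-methoxy-2,8-dimethylchroman-4-one F11.
- Oxygen transfer to a rhodium carbenoid (dimethyl diazomalonate, Rh2(OAc)4 cat., toluene, 80 °C) restores the alkene and gives 17.

Step 11. Protonation of the trisubstituted alkene by adventitious acid with hydride capture, or loss of a proton from the C4 cation to a 2H-chromene, may compete with the ionic reduction. The fallback sets out from 18 and comes back at 19, and replaces the cationic deoxygenation by a radical one.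
- 1,1'-Thiocarbonyldiimidazole, DMAP (cat.), 1,2-dichloroethane, 60 °C gives O-{(2R,4RS)-6-methoxy-2,8-dimethyl-2-[(4R,8S)-4,8,12-trimethyltridec-11-en-1-yl]chroman-4-yl} 1H-imidazole-1-carbothioate F12.
- Bu3SnH, AIBN, toluene, 90 °C (Barton–McCombie deoxygenation through the benzylic C4 radical) gives 19.

**Further compounds**
F1 | step 8 | ethyl 4-(2-hydroxy-5-methoxy-3-methylphenyl)-2,4-dioxobutanoate | CCOC(=O)C(=O)CC(=O)c1cc(OC)cc(C)c1O
F2 | step 8 | ethyl 6-methoxy-8-methyl-4-oxo-4H-chromene-2-carboxylate | CCOC(=O)C1=CC(=O)c2cc(OC)cc(C)c2O1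
F3 | step 8 | 4-[(tert-butyldimethylsilyl)oxy]-2-(ethoxycarbonyl)-6-methoxy-8-methylchromenylium trifluoromethanesulfonate | CCOC(=O)c1cc(O[Si](C)(C)C(C)(C)C)c2cc(OC)cc(C)c2[o+]1.[O-]S(=O)(=O)C(F)(F)F
F4 | step 8 | ethyl (2S)-4-[(tert-butyldimethylsilyl)oxy]-6-methoxy-8-methyl-2-[(4R,8S)-4,8,12-trimethyltridec-11-en-1-yn-1-yl]-2H-chromene-2-carboxylate | CC(C)=CCC[C@@H](C)CCC[C@@H](C)CC#C[C@]1(C(=O)OCC)C=C(O[Si](C)(C)C(C)(C)C)c2cc(OC)cc(C)c2O1
F5 | step 8 | ethyl (2S)-6-methoxy-8-methyl-4-oxo-2-[(4R,8S)-4,8,12-trimethyltridec-11-en-1-yn-1-yl]chromane-2-carboxylate | CC(C)=CCC[C@@H](C)CCC[C@@H](C)CC#C[C@]1(C(=O)OCC)CC(=O)c2cc(OC)cc(C)c2O1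
F6 | step 8 | ethyl (2R)-6-methoxy-8-methyl-4-oxo-2-[(4R,8S)-4,8,12-trimethyltridec-11-en-1-yl]chromane-2-carboxylate | CC(C)=CCC[C@@H](C)CCC[C@@H](C)CCC[C@]1(C(=O)OCC)CC(=O)c2cc(OC)cc(C)c2O1
F7 | step 8 | (2R,4RS)-2-(hydroxymethyl)-6-methoxy-8-methyl-2-[(4R,8S)-4,8,12-trimethyltridec-11-en-1-yl]chroman-4-ol | CC(C)=CCC[C@@H](C)CCC[C@@H](C)CCC[C@]1(CO)CC(O)c2cc(OC)cc(C)c2O1
F8 | step 8 | {(2R)-6-methoxy-8-methyl-2-[(4R,8S)-4,8,12-trimethyltridec-11-en-1-yl]chroman-2-yl}methanol | CC(C)=CCC[C@@H](C)CCC[C@@H](C)CCC[C@]1(CO)CCc2cc(OC)cc(C)c2O1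
F9 | step 8 | {(2R)-6-methoxy-8-methyl-2-[(4R,8S)-4,8,12-trimethyltridec-11-en-1-yl]chroman-2-yl}methyl 4-methylbenzenesulfonate | CC(C)=CCC[C@@H](C)CCC[C@@H](C)CCC[C@]1(COS(=O)(=O)c3ccc(C)cc3)CCc2cc(OC)cc(C)c2O1
F10 | step 9 | (2S)-2-[(4R,8S)-10-(3,3-dimethyloxiran-2-yl)-4,8-dimethyldec-1-yn-1-yl]-6-methoxy-2,8-dimethylchroman-4-one | CC1(C)OC1CC[C@@H](C)CCC[C@@H](C)CC#C[C@]2(C)CC(=O)c3cc(OC)cc(C)c3O2
F11 | step 9 | (2R)-2-[(4R,8S)-10-(3,3-dimethyloxiran-2-yl)-4,8-dimethyldecyl]-6-methoxy-2,8-dimethylchroman-4-one | CC1(C)OC1CC[C@@H](C)CCC[C@@H](C)CCC[C@]2(C)CC(=O)c3cc(OC)cc(C)c3O2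
F12 | step 11 | O-{(2R,4RS)-6-methoxy-2,8-dimethyl-2-[(4R,8S)-4,8,12-trimethyltridec-11-en-1-yl]chroman-4-yl} 1H-imidazole-1-carbothioate | CC(C)=CCC[C@@H](C)CCC[C@@H](C)CCC[C@]1(C)CC(OC(=S)n3ccnc3)c2cc(OC)cc(C)c2O1
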